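All runs were generated by integration for an exercise.

The amounts came first: 0.80 M of free monomer against 20 mM of initiator, with 0.240 M of transfer agent, and I had to decide whether a flask so charged should be stopped at 1.5 h or left until 3.0 h.

all flasks: free monomer 0.80 M
- teal: transfer agent 0.24 M; initiator 10 mM; run made earlier
- south-west: transfer agent 0.240 M; initiator 20 mM; time 3.0 h
- east: transfer agent 0.240 M; initiator 20 mM; time 1.5 h

teal run (percent of the free monomer charged)

| time / min | monomer in chains / % |
|---|---|
| 3.00 | 0.1 |
| 8.00 | 1.1 |
| 15.0 | 5.1 |
| 25.0 | 4.9 |
| 30.0 | 8.2 |
| 40.0 | 10.9 |
| 50.0 | 11.7 |

(each reading ± 1 percentage point)

* which of the two ends with the longer chains by the average number of monomer units in a chain (chains begun, living or dead) ("neither" if they lie within 10%) (south-west / east / neither)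
* average number of monomer units in a chain (chains begun, living or dead) at the end, south-west
* average number of monomer units in a chain (chains begun, living or dead) at the end, east

- the average divides the monomer in chains by the number of chains begun, living and dead together
- the earlier runs do not show the number of chains; that part of a forecast is a guess
- no earlier run changes the charge of initiator; that part of a forecast is a guess

Leaving it was worth the time if the chains went on lengthening. I took it that each initiator began one chain and that nothing else began any, so the count of chains stopped near the charge. The average length was then x·L, where x is the fraction of free monomer reacted and L is the length ceiling, free monomer charged over initiator charged, 40.0.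

For x I treated the free monomer as pseudo-first-order, so that x = 1 − exp(−kt). The last teal reading, 11.7% at 50.0 min, with a scatter of 1 percentage point, gave k = 0.149 h⁻¹. I scaled this by the ratio of initiator charges, a guess since no earlier run varied them, to 0.299 h⁻¹. That put x at 36.1% in east and 59.2% in south-west, so lengths of 14.4 and 23.7. South-west came out longer than east, well beyond the margin of 10%, and I would have left the flask until 3.0 h.

The forecast said neither, with 15 units for south-west and 15 for east, the average being “nearly independent of time”.

The flasks gave south-west as the longer, 16.8 units against 12.6 for east.

    free monomer + initiator → living end + monomer in chains (k = 0.00180 L mol⁻¹ s⁻¹)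
    free monomer + living end → monomer in chains + living end, rate k2*[living end]*[free monomer] (k = 0.00640 L mol⁻¹ s⁻¹)
    living end + transfer agent → dead chain (kL = 1.60 × 10⁻⁴ L mol⁻¹ s⁻¹)
    initiator → spent initiator A (k = 6.90 × 10⁻⁵ s⁻¹)
    2 living end → dead end B (k = 0.0100 L mol⁻¹ s⁻¹)

Monomer in chains in south-west reached 40.1%, less than my 59.2%. The gap between the flasks is the difference in time: east, at 12.6 units, stands at 16.8 when given the time of south-west. In east at 1.50 h initiator was down to 0.112% of its charge, and the further time in south-west carried monomer in chains from 29.9% to 40.1%, onto chains already begun. L times those shares gives 12.0 for east and 16.0 for south-west. For the neighbour charged with 0.080 M of initiator and held to 1.5 h, the ceiling falls to 10.0, and its 58.1% of monomer in chains gives 5.81, against the 6.18 that flask gave.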